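**Retrosynthetic overview**
1. Target 9 ⇐ sulfone 8 by reductive cleavage of a traceless C11–SO2Ph group.
2. 8 ⇐ C11–C12 bond: α-sulfonyl carbanion of bicyclic sulfone 6 + (2E,6E)-farnesyl bromide 1, so one C15 bromide supplies both halves.
3. 6 ⇐ acyclic (2E,6E)-farnesyl phenyl sulfone 3 by a one-flask, enantioselective, proton-initiated bicyclisation.
4. Ring order: ring A first (C4–C5 bond, chiral acid, fixes C5), then ring B in the same flask (C9–C10 bond, chair–chair relay to C10 and C9), ending with H7 loss to the 7-ene.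
5. 3 ⇐ 1 + sodium benzenesulfinate 2.

**Assumptions**
- Drimane/polypodane numbering is used: ring carbons C1–C10, C11 is the side-chain carbon on C9.
- The chiral ligand of step 2, (R)-2-(2-fluorobenzyloxy)-2'-hydroxy-1,1'-binaphthyl, is made beforehand by one O-benzylation of commercial (R)-BINOL and is treated as a reagent. With SnCl4 it only passes a proton on and is not consumed.
- The (R)-ligand is taken to give the (5S,10S) series, as it does in the related cyclisation leading to (−)-ambrox; if the sense proved opposite, the (S)-ligand would be used.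

**Step 1**
Reactants: 1 (2E,6E)-farnesyl bromide; 2 sodium benzenesulfinate
Product: 3 (2E,6E)-farnesyl phenyl sulfone
Conditions: DMF, 0 °C → rt, 12 h
Reagents that add atoms: none
Why: SN2 S-alkylation of the ambident sulfinate at the primary allylic carbon gives the sulfone without touching the E-alkenes, and no stereocentre is formed.

**Step 2**
Reactants: 3 (2E,6E)-farnesyl phenyl sulfone
Product: 6 (5S,9S,10S)-11-(phenylsulfonyl)drim-7-ene, via (S)-α-monocyclofarnesyl phenyl sulfone 4 (not isolated), via (S)-γ-monocyclofarnesyl phenyl sulfone 5 (not isolated)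
Conditions: (R)-2-(2-fluorobenzyloxy)-2'-hydroxy-1,1'-binaphthyl·SnCl4 (1.5 equiv), CH2Cl2, −78 °C, 48 h; then FSO3H (6 equiv), i-PrNO2, −78 °C, 30 min; Et3N; recrystallise
Reagents that add atoms: none
Why: Proposed new method: the chiral Lewis-acid-assisted Brønsted acid protonates the terminal isopropylidene face-selectively with concerted chair closure of ring A (sets C5 as S), and the superacid then re-ionises olefins 4 and 5 at C10 so that the sulfone-deactivated E-alkene closes ring B through a second chair (anti addition relays C5 to 10S and 9S, trans-decalin, 9-H α) before the C8 cation loses H7 to give the 7-ene; the closest known reaction types are the two-stage chiral-then-achiral acid polyene cyclisation of homofarnesyl ethers and the racemic superacid bicyclisation of farnesyl sulfones, merged here in one flask.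

**Step 3**
Reactants: 6 (5S,9S,10S)-11-(phenylsulfonyl)drim-7-ene; 1 (2E,6E)-farnesyl bromide
Product: 8 (5S,9S,10S,13E,17E)-11-(phenylsulfonyl)polypoda-7,13,17,21-tetraene, via C11-lithiated sulfone 7 (not isolated)
Conditions: n-BuLi (1.1 equiv), THF–DMPU, −78 °C, 30 min; then 1 (1.3 equiv), −78 → −20 °C
Reagents that add atoms: none
Why: α-Sulfonyl carbanion alkylation (Biellmann–Julia allyl coupling) occurs by SN2 at the primary allylic carbon with retention of the E-geometry, and the new C11 centre forms as an epimer mixture that is erased in step 4 while C5, C9 and C10 are untouched.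

**Step 4**
Reactants: 8 (5S,9S,10S,13E,17E)-11-(phenylsulfonyl)polypoda-7,13,17,21-tetraene
Product: 9 α-polypodatetraene, (5S,9S,10S,13E,17E)-polypoda-7,13,17,21-tetraene
Conditions: 6% Na(Hg) (6 equiv Na), Na2HPO4 (4 equiv), MeOH–THF 1:1, −20 → 0 °C
Reagents that add atoms: none
Why: Reductive desulfonylation by electron transfer from sodium amalgam cleaves the C11–S bond and methanol protonates C11, while the isolated trisubstituted alkenes are not reduced and, the sulfone not being allylic, cannot shift, so all three stereocentres and both E-alkenes survive.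

**Compound list**
1 | (2E,6E)-farnesyl bromide, (2E,6E)-1-bromo-3,7,11-trimethyldodeca-2,6,10-triene | CC(C)=CCC/C(C)=C/CC/C(C)=C/CBr | starting material
2 | sodium benzenesulfinate | [Na+].[O-]S(=O)c1ccccc1 | starting material
3 | (2E,6E)-farnesyl phenyl sulfone, [(2E,6E)-3,7,11-trimethyldodeca-2,6,10-trien-1-yl]sulfonylbenzene | CC(C)=CCC/C(C)=C/CC/C(C)=C/CS(=O)(=O)c1ccccc1 | intermediate
4 | (S)-α-monocyclofarnesyl phenyl sulfone, {(2E)-3-methyl-5-[(1S)-2,6,6-trimethylcyclohex-2-en-1-yl]pent-2-en-1-yl}sulfonylbenzene | O=S(=O)(c1ccccc1)C/C=C(C)/CC[C@@H]1C(C)=CCCC1(C)C | intermediate (not isolated)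
5 | (S)-γ-monocyclofarnesyl phenyl sulfone, {(2E)-5-[(1S)-2,2-dimethyl-6-methylidenecyclohexyl]-3-methylpent-2-en-1-yl}sulfonylbenzene | O=S(=O)(c1ccccc1)C/C=C(C)/CC[C@@H]1C(=C)CCCC1(C)C | intermediate (not isolated)
6 | (5S,9S,10S)-11-(phenylsulfonyl)drim-7-ene, {[(1S,4aS,8aS)-2,5,5,8a-tetramethyl-1,4,4a,5,6,7,8,8a-octahydronaphthalen-1-yl]methyl}sulfonylbenzene; trans-decalin, 9-H anti to the C10 methyl | O=S(=O)(c1ccccc1)C[C@H]1C(C)=CC[C@H]2C(C)(C)CCC[C@]12C | intermediate
7 | C11-lithiated sulfone, (5S,9S,10S)-11-lithio-11-(phenylsulfonyl)drim-7-ene | [Li]C([C@H]1C(C)=CC[C@H]2C(C)(C)CCC[C@]12C)S(=O)(=O)c1ccccc1 | intermediate (not isolated)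
8 | (5S,9S,10S,13E,17E)-11-(phenylsulfonyl)polypoda-7,13,17,21-tetraene, mixture of C11 epimers | CC(C)=CCC/C(C)=C/CC/C(C)=C/CC([C@H]1C(C)=CC[C@H]2C(C)(C)CCC[C@]12C)S(=O)(=O)c1ccccc1 | intermediate
9 | α-polypodatetraene (CNP0141177.1), (4aS,5S,8aS)-1,1,4a,6-tetramethyl-5-[(3E,7E)-4,8,12-trimethyltrideca-3,7,11-trien-1-yl]-1,2,3,4,4a,5,8,8a-octahydronaphthalene | CC(C)=CCC/C(C)=C/CC/C(C)=C/CC[C@H]1C(C)=CC[C@H]2C(C)(C)CCC[C@]12C | target

**Step count**
Total: 4 steps (5 operations if the one-step ligand preparation is counted). Longest linear sequence: 4 (1 → 3 → 6 → 8 → 9).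

**Three steps most likely to fail**

Step 2 is the weakest point. The enantiomeric excess may be only moderate and must be raised by recrystallising crystalline 6. Any 3 left when the superacid is added cyclises racemically, and the sulfone may bind SnCl4 or give some 8(12)- or 8-ene isomers. Fallback: setting out again from 3, FSO3H alone (i-PrNO2, −78 °C, Et3N quench) gives the racemic bicyclisation, so 6 forms together with its mirror image, (5R,9R,10R)-11-(phenylsulfonyl)drim-7-ene F1. The two are separated by preparative chromatography on a cellulose tris(3,5-dimethylphenylcarbamate) phase. Stereochemistry then comes from resolution instead of induction, and the route is rejoined at 6.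

Step 3 may be slow because carbanion 7 sits next to the C9 methine, which is flanked by the C10 quaternary centre and the C8 methyl. Fallback: setting out from 6 (through 7), SN2 alkylation is replaced by carbonyl addition and Julia olefination. 7 adds at −78 °C to commercial (2E,6E)-farnesal to give the lithium β-alkoxide, lithium 11-(phenylsulfonyl)polypoda-7,13,17,21-tetraen-12-olate F2. This is trapped in the flask with Ac2O as 12-acetoxy-11-(phenylsulfonyl)polypoda-7,13,17,21-tetraene F3. Na(Hg) in MeOH–THF then gives reductive elimination to the conjugated diene (11E,13E,17E)-polypoda-7,11,13,17,21-pentaene F4. Its only disubstituted alkene is saturated by diimide (2-nitrobenzenesulfonylhydrazide, Et3N, CH2Cl2, rt, stopped after one equivalent), which is far slower on trisubstituted alkenes, and the route is rejoined at 9.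

Step 4 may suffer from slow electron transfer to the hindered secondary sulfone or from partial cleavage on the aryl side. Fallback: setting out from 8, electron-transfer cleavage is replaced by oxidative desulfonylation and carbonyl deoxygenation. n-BuLi (THF, −78 °C) gives the tertiary carbanion, 11-lithio-11-(phenylsulfonyl)polypoda-7,13,17,21-tetraene F5. This is oxidised in the flask with Me3SiOOSiMe3 to (13E,17E)-polypoda-7,13,17,21-tetraen-11-one F6. The ketone is β,γ-unsaturated on both sides, so it is handled neutral and cold. Its hydrazone, (13E,17E)-polypoda-7,13,17,21-tetraen-11-one N-tosylhydrazone F7 (TsNHNH2, MeOH, rt, no acid), is reduced with catecholborane and then NaOAc·3H2O. This converts a non-conjugated hydrazone to CH2 without olefin migration, and the route is rejoined at 9.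

**Further compounds**
F1 | step 2 | (5R,9R,10R)-11-(phenylsulfonyl)drim-7-ene (enantiomer of 6) | O=S(=O)(c1ccccc1)C[C@@H]1C(C)=CC[C@@H]2C(C)(C)CCC[C@@]12C
F2 | step 3 | lithium (5S,9S,10S,13E,17E)-11-(phenylsulfonyl)polypoda-7,13,17,21-tetraen-12-olate, diastereomer mixture | CC(C)=CCC/C(C)=C/CC/C(C)=C/C(O[Li])C([C@H]1C(C)=CC[C@H]2C(C)(C)CCC[C@]12C)S(=O)(=O)c1ccccc1
F3 | step 3 | (5S,9S,10S,13E,17E)-12-acetoxy-11-(phenylsulfonyl)polypoda-7,13,17,21-tetraene, diastereomer mixture | CC(C)=CCC/C(C)=C/CC/C(C)=C/C(OC(C)=O)C([C@H]1C(C)=CC[C@H]2C(C)(C)CCC[C@]12C)S(=O)(=O)c1ccccc1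
F4 | step 3 | (5S,9S,10S,11E,13E,17E)-polypoda-7,11,13,17,21-pentaene | CC(C)=CCC/C(C)=C/CC/C(C)=C/C=C/[C@H]1C(C)=CC[C@H]2C(C)(C)CCC[C@]12C
F5 | step 4 | (5S,9S,10S,13E,17E)-11-lithio-11-(phenylsulfonyl)polypoda-7,13,17,21-tetraene | CC(C)=CCC/C(C)=C/CC/C(C)=C/CC([Li])([C@H]1C(C)=CC[C@H]2C(C)(C)CCC[C@]12C)S(=O)(=O)c1ccccc1
F6 | step 4 | (5S,9S,10S,13E,17E)-polypoda-7,13,17,21-tetraen-11-one | CC(C)=CCC/C(C)=C/CC/C(C)=C/CC(=O)[C@H]1C(C)=CC[C@H]2C(C)(C)CCC[C@]12C
F7 | step 4 | (5S,9S,10S,13E,17E)-polypoda-7,13,17,21-tetraen-11-one N-tosylhydrazone | CC(C)=CCC/C(C)=C/CC/C(C)=C/CC(=NNS(=O)(=O)c1ccc(C)cc1)[C@H]1C(C)=CC[C@H]2C(C)(C)CCC[C@]12C
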